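## Structural features

The target is a 1-aryltetralin cyclolignan. Locants used throughout: C1 carries the guaiacyl ring C (4-hydroxy-3-methoxyphenyl), C2 and C3 carry the hydroxymethyl groups (exocyclic carbons C2a and C3a), C4 is the benzylic methylene, and C4a–C8a form the aromatic ring A fused to the saturated ring B. Ring A is pentasubstituted: methyl ethers on C5 and C6, a free phenol on C7, hydrogen on C8, and the two fusion carbons. C1 (R), C2 (S) and C3 (S) are contiguous and all-trans, so the aryl group and both CH2OH groups can sit equatorial on the half-chair. Because this is the thermodynamic arrangement, C2 and C3 can be corrected by equilibration while they are alpha to esters, whereas C1, a non-enolisable diarylmethine, must be set absolutely. The fragile points are the two electron-rich phenols (oxidation) and the doubly benzylic C1–H, which is base-labile as long as it is also propargylic or allylic in early intermediates. The real difficulty is ring A: one free hydroxyl among three contiguous oxygens, next to two adjacent carbon substituents, with no ambiguity of position allowed. The key step uses the fact that C4a–C5(OMe)–C6(OMe)–C7(O) is oxygenated exactly like the four carbons of dimethyl squarate, while C8 (H) and C8a (bonded to C1) are the two carbons of a trans-alkene. Thermal ring expansion of the derived 4-alkenylcyclobutenone therefore forms C4a–C8a and places every ring A substituent by connectivity.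

## Logic of the disconnections

29 back to 27: the O–benzyl bond on ring C is cut and the two CH2OH groups are taken back to esters (28, then 27). The ester level is chosen because it makes C2 and C3 epimerisable, so the all-trans array can be reached under thermodynamic control, and because the benzyl ether is the one phenol mask that survives everything before it. The forward steps must reduce a hindered vicinal diester cleanly and cleave only the benzylic C–O bond.

27 and 26 back to 24: the C2–C3 bond of ring B is cut. Both carbons are alpha to ester carbonyls, so the bond can be made by joining two enolates with loss of two electrons. This removes ring B and two stereocentres and leaves an open chain with C1 as the only stereocentre. The forward step demands complete double enolisation and ring closure faster than intermolecular coupling; the configuration at C2 and C3 need not be perfect because 26 is equilibrated on the way to 27.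

24 back to 18 and 19 (through 23, 21 and 20): the C4–C4a aryl–alkyl bond is cut, and the C2a ester is traced to a silyl-protected primary alcohol. The C4a oxygen of 17 is the only free hydroxyl, so it becomes the triflate leaving group of 18, and the three-carbon arm C4–C3–C3a arrives from 19 already at the ester level. The forward steps demand cross-coupling at an electron-rich aryl triflate with two ortho substituents, and release of the primary silyl ether without loss of the aryl silyl ether.

17 back to 14: the C4a–C8a bond is cut, which dismantles the whole of ring A into a cyclobutenone carrying the squarate oxygen pattern and an E-alkenyl group. This is the largest simplification of the plan, because a pentasubstituted benzene with differentiated oxygens is traded for a symmetrical four-carbon building block. The forward step demands that the ring opens with the silyloxy group turning outward and that nothing disturbs C1.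

14 back to 10 and 11: the bond between the carbinol carbon (C7) and the alkenyl carbon (C8) is cut. 11 is symmetrical, so 1,2-addition of an alkenyl nucleophile has no regiochemical issue. The forward step demands an alkenyllithium of fixed E geometry that does not deprotonate C1–H, and capture of the tertiary alkoxide on silicon before it can rearrange.

10 back to 5 (through 8, 7 and 6): the C8–I bond, the O–Si bond, the C–Si bond of the alkyne cap and the ester oxidation level are changed. An E-alkenyl iodide comes reliably from a terminal alkyne by syn hydrometalation, and the ester must be reduced and masked because it would not survive an alkenyllithium. The forward steps demand that the propargylic C1–H is never exposed to strong base.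

5 back to 3 and 4: the C1–aryl bond to ring C is cut. A catalytic asymmetric conjugate addition sets the only stereocentre that cannot be corrected later. The forward step demands 1,4- over 1,6-addition on the enyne and high facial selectivity.

3 back to 1 and 2: the sp–sp2 bond between C8a and C1 is cut, giving two bought fragments. The forward step must keep the E geometry of 2.

## Other disconnections considered

Alternative 1: The cut goes through C2–C3 and C1–C8a at once, so ring B is assembled from two cinnamoyl units held on the nitrogens of a C2-symmetric imidazolidinone (of the handedness that delivers C1 and C2 as in the target), the diacyl compound A1. In the forward step FeCl3 (trivalent iron) or a laccase with O2 would take one electron from the feruloyl phenol. The phenoxyl radical, with spin at C2, would add to C3 of the neighbouring acrylimide; after a second oxidation and loss of the C3 proton, the ring C quinone methide would be attacked at C1 by C8a to give the bridged dihydronaphthalene A2.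
- In its favour: two C–C bonds, ring B and the C1 and C2 stereocentres would arise in one operation from two cinnamic acids, ring C needs no protecting group, and the route could be about half as long. On step economy and convergence it is the better plan.
- Against it here: the ring A partner is not a phenol, so the cascade relies on an electrophilic radical adding to an electron-poor acrylimide in competition with intermolecular dimerisation of the feruloyl radical. Facial control at C1 and C2 must be relayed from a remote auxiliary through a seven-membered diacylurea. A2 stays exposed to the oxidant and could be over-oxidised to the arylnaphthalene. The C3=C4 bond must still be reduced with the C3 hydrogen trans to C2. Ring A must be supplied as a pentasubstituted benzaldehyde with its oxygens already differentiated.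
- Comparison: the alternative closes ring B but takes ring A ready-made, whereas the chosen plan builds ring A and closes ring B later. A radical–cation cascade is less predictable than a thermal electrocyclic sequence, and C1 is more securely set by a catalyst-controlled conjugate addition. The two plans are equal in that C3 finally rests on thermodynamic control.

Alternative 2: The cut goes through C4a–C8a and C7–C8, so rings A and B would form together from the furan-tethered ynoate A3, in which a 3,4-dimethoxyfuran supplies C4a, C5, C6 and C7 and the alkyne supplies C8 and C8a. In the forward step heating would bring about the intramolecular [4+2] cycloaddition, and a trace of CF3CO2H would open the oxygen bridge at C4a so that loss of the C7 proton gives the phenol A4.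
- In its favour: regiochemistry of ring A is again fixed by connectivity and the C7 hydroxyl emerges free, so on this point it is the equal of the chosen plan. It closes two rings in one step and needs no triflate, no cross-coupling and no separate ring B closure, where it is the better plan.
- Against it here: A4 carries an ester on C8 that the target lacks, so saponification and protodecarboxylation are added. All three stereocentres must be built beforehand in an open chain, without the help of thermodynamic control in a ring. C1–H in A3 is propargylic, benzylic and gamma to the ester, so isomerisation to the allenoate under heat or trace base would erase the stereocentre. 2-Alkyl-3,4-dimethoxyfurans are acid-sensitive and costly.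
- Comparison: both plans create ring A by a thermal pericyclic step from a small oxygenated ring. The alternative forms more bonds per step, but the stereotriad synthesis and the removal of the activating ester would probably bring the step count close to that of the chosen plan, with a greater risk to C1.

Alternative 3: The cut is made at C1–C2, so ring B would close from the benzhydrol aldehyde A5, which carries C3 as its only stereocentre. In the forward step a diarylprolinol silyl ether with a carboxylic acid co-catalyst would dehydrate the 4-hydroxybenzhydrol to the ring C p-quinone methide and convert the aldehyde into its enamine, which would add through C2 to C1 to give the all-trans aldehyde A6.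
- In its favour: C1 and C2 would be set together under catalyst control, the ring C phenol is used rather than protected, no metal is needed, and the endgame is only reduction and debenzylation. In directness of stereocontrol at C1 and C2 and in protecting-group economy it is the better plan.
- Against it here: A5 needs ring A as a ready-made arene with the 5,6-dimethoxy-7-oxy pattern and two ortho carbon substituents, which is exactly the regiochemical problem the squarate route avoids. C3 must be set separately and must match the catalyst. The configuration at C1 depends on the geometry of a cyclic transition state, not on a direct catalyst contact.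
- Comparison: the alternative is an ionic 1,6-addition that leaves ring A to classical arene chemistry, while the chosen plan is pericyclic and makes ring A itself. The alternative is probably shorter after the arene is in hand; the chosen plan is more certain about substituent placement on ring A.

Key step: step 8

Abbreviations: Ar = 4-(benzyloxy)-3-methoxyphenyl; TBS = tert-butyldimethylsilyl; TIPS = triisopropylsilyl.

Assumption: ethyl (E)-3-iodoacrylate and BrZnCH2CH2CO2Et (THF solution) are taken as bought, and the enantiomer of the chiral diene is the one whose rhodium complex delivers aryl to the Si face at C3 of 3 (the antipodal ligand serves if the sense is the reverse).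

Step 1
Reactants: 1 (triisopropylsilyl)acetylene; 2 ethyl (E)-3-iodoacrylate
Product: 3 ethyl (E)-5-(triisopropylsilyl)pent-2-en-4-ynoate
Conditions: Pd(PPh3)2Cl2 (2 mol %), CuI (4 mol %), Et3N, THF, rt
Reagents that add atoms: none
Why: Sonogashira coupling of a terminal alkyne with an electron-poor alkenyl iodide; zerovalent palladium formed in situ inserts into C–I, the copper acetylide transmetalates, and the E geometry is retained.

Step 2
Reactants: 3 ethyl (E)-5-(triisopropylsilyl)pent-2-en-4-ynoate; 4 4-(benzyloxy)-3-methoxyphenylboronic acid
Product: 5 ethyl (3R)-3-Ar-5-(triisopropylsilyl)pent-4-ynoate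
Conditions: 4 (1.5 equiv), [RhCl(C2H4)2]2 (2.5 mol %), (S,S)-Ph-bod* (5.5 mol %), KOH (0.1 equiv), 1,4-dioxane/H2O, 40 °C
Reagents that add atoms: none
Why: Hayashi–Miyaura asymmetric 1,4-addition: the aryl complex of monovalent rhodium adds across the enoate while the bulky TIPS cap keeps the alkyne terminus out of play (no 1,6-addition). The C2-symmetric diene leaves one enoate face open, so aryl goes to the Si face of C3 (the future C1) and protonation of the oxa-π-allyl gives the R ester.

Step 3
Reactants: 5 ethyl (3R)-3-Ar-5-(triisopropylsilyl)pent-4-ynoate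
Product: 6 (3R)-3-Ar-5-(triisopropylsilyl)pent-4-yn-1-ol
Conditions: LiAlH4, THF, 0 °C
Reagents that add atoms: none
Why: Hydride reduction of the ester to the primary alcohol leaves the silylalkyne and the benzyl ether untouched; taking the ester out first also removes the acidic alpha protons that could relay a fluoride-induced migration of unsaturation toward the carbonyl.

Step 4
Reactants: 6 (3R)-3-Ar-5-(triisopropylsilyl)pent-4-yn-1-ol
Product: 7 (3S)-3-Ar-pent-4-yn-1-ol
Conditions: Bu4NF (1.5 equiv), AcOH (1.0 equiv), THF, 0 °C → rt
Reagents that add atoms: none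
Why: Fluoride-induced protodesilylation of the alkynylsilane; the AcOH buffer keeps the medium too weakly basic to remove the propargylic benzylic C1–H, so the stereocentre is retained (the descriptor becomes S only because ethynyl ranks below aryl).

Step 5
Reactants: 7 (3S)-3-Ar-pent-4-yn-1-ol
Product: 8 tert-butyl{[(3S)-3-Ar-pent-4-yn-1-yl]oxy}dimethylsilane
Conditions: TBSCl, imidazole, CH2Cl2, rt
Reagents that add atoms: tert-butyldimethylsilyl chloride, CC(C)(C)[Si](C)(C)Cl
Why: Standard silylation of a primary alcohol; the ether removes the acidic O–H before the organozirconium and organolithium steps and is later cleavable by acid in the presence of an aryl silyl ether.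

Step 6
Reactants: 8 tert-butyl{[(3S)-3-Ar-pent-4-yn-1-yl]oxy}dimethylsilane
Product: 10 tert-butyl{[(3S,4E)-3-Ar-5-iodopent-4-en-1-yl]oxy}dimethylsilane, via alkenylzirconocene chloride 9 (not isolated)
Conditions: Cp2Zr(H)Cl (1.3 equiv), THF, rt, dark; then I2, 0 °C
Reagents that add atoms: iodine, [I][I]
Why: Hydrozirconation adds Zr–H syn across the terminal alkyne with zirconium on the terminal carbon, and iodinolysis of the C–Zr bond with retention gives the E-alkenyl iodide; ethers are inert to the hydride.

Step 7
Reactants: 10 tert-butyl{[(3S,4E)-3-Ar-5-iodopent-4-en-1-yl]oxy}dimethylsilane; 11 dimethyl squarate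
Product: 14 4-[(1E,3S)-3-Ar-5-(TBSO)pent-1-en-1-yl]-4-(TBSO)-2,3-dimethoxycyclobut-2-en-1-one (both epimers at the ring carbon), via alkenyllithium 12 (not isolated), via lithium alkoxide 13 (not isolated)
Conditions: tBuLi (2.0 equiv), Et2O, −78 °C; then 11, THF, −78 °C; then TBSOTf (1.3 equiv), −78 → 0 °C
Reagents that add atoms: tert-butyldimethylsilyl trifluoromethanesulfonate, CC(C)(C)[Si](C)(C)OS(=O)(=O)C(F)(F)F
Why: Iodine–lithium exchange is faster than any deprotonation at −78 °C and keeps the alkene geometry; the alkenyllithium adds 1,2 to one of the two equivalent carbonyl groups of the squarate, and the tertiary alkoxide is silylated before it can rearrange. The new ring stereocentre is uncontrolled and irrelevant because step 8 destroys it.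

Step 8
Reactants: 14 4-[(1E,3S)-3-Ar-5-(TBSO)pent-1-en-1-yl]-4-(TBSO)-2,3-dimethoxycyclobut-2-en-1-one
Product: 17 2-[(1R)-1-Ar-3-(TBSO)propyl]-4-(TBSO)-5,6-dimethoxyphenol, via dienylketene 15 (not isolated), via cyclohexadienone 16 (not isolated)
Conditions: p-xylene (0.02 M, degassed), 140 °C
Reagents that add atoms: none
Why: This is the thermal ring expansion of a squarate-derived 4-alkenylcyclobutenone (Moore rearrangement), the closest known reaction type, long used to turn such adducts into mono-protected hydroquinones. Heating breaks the ring bond between the carbonyl carbon and the carbinol carbon in a conrotatory 4π electrocyclic opening to give dienylketene 15. The ketene carbon (future C4a) then bonds to the alkene terminus (future C8a) in a 6π electrocyclisation, a pericyclic closure in which all six ring atoms come from the conjugated triene, giving cyclohexa-2,4-dienone 16, and enolisation of 16 delivers aromatic ring A. The selectivity needed is torquoselectivity: the silyloxy group, a π-donor, rotates outward and so puts the alkenyl group inward, cis to the ketene, which is the only geometry that can cyclise; the E alkene keeps the bulky C1 substituent on the outside of the closing triene. Regiochemistry follows from connectivity: the four squarate carbons become C4a, C5, C6 and C7 and the alkene carbons become C8 and C8a, with the C7 oxygen silylated and the C4a oxygen free. No lasting stereocentre is formed, since the sp3 C8a of 16 is lost on aromatisation and both ring epimers of 14 converge. C1 takes part in no bond change under these neutral conditions and is carried through unchanged (the descriptor becomes R only because ring A now outranks ring C).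

Step 9
Reactants: 17 2-[(1R)-1-Ar-3-(TBSO)propyl]-4-(TBSO)-5,6-dimethoxyphenol
Product: 18 2-[(1R)-1-Ar-3-(TBSO)propyl]-4-(TBSO)-5,6-dimethoxyphenyl trifluoromethanesulfonate
Conditions: Tf2O (1.3 equiv), pyridine, CH2Cl2, 0 °C
Reagents that add atoms: trifluoromethanesulfonic anhydride, O=S(=O)(OS(=O)(=O)C(F)(F)F)C(F)(F)F
Why: O-Sulfonylation of the only free hydroxyl turns the C4a oxygen into a leaving group for cross-coupling while C7 stays masked as its silyl ether.

Step 10
Reactants: 18 2-[(1R)-1-Ar-3-(TBSO)propyl]-4-(TBSO)-5,6-dimethoxyphenyl trifluoromethanesulfonate; 19 (3-ethoxy-3-oxopropyl)zinc bromide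
Product: 20 ethyl 3-{2-[(1R)-1-Ar-3-(TBSO)propyl]-4-(TBSO)-5,6-dimethoxyphenyl}propanoate
Conditions: 19 (2.5 equiv, 0.5 M in THF), Pd(OAc)2 (5 mol %), SPhos (10 mol %), THF, 65 °C
Reagents that add atoms: none
Why: Negishi coupling of an aryl triflate with a zinc homoenolate: zerovalent palladium carrying the bulky electron-rich biarylphosphine inserts into the hindered C–O bond, the ester-stabilised alkylzinc transmetalates, and reductive elimination outruns β-hydride elimination. C4, C3 and C3a arrive in one step at the right oxidation level.

Step 11
Reactants: 20 ethyl 3-{2-[(1R)-1-Ar-3-(TBSO)propyl]-4-(TBSO)-5,6-dimethoxyphenyl}propanoate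
Product: 21 ethyl 3-{2-[(1R)-1-Ar-3-hydroxypropyl]-4-(TBSO)-5,6-dimethoxyphenyl}propanoate
Conditions: 10-camphorsulfonic acid (0.1 equiv), EtOH/CH2Cl2, 0 °C → rt
Reagents that add atoms: none
Why: Acid-catalysed solvolysis cleaves a primary alkyl silyl ether much faster than an aryl silyl ether, whose oxygen is poorly basic, so only the side-chain alcohol is released; ethanol as co-solvent prevents ester scrambling.

Step 12
Reactants: 21 ethyl 3-{2-[(1R)-1-Ar-3-hydroxypropyl]-4-(TBSO)-5,6-dimethoxyphenyl}propanoate
Product: 23 (3R)-3-Ar-3-[5-(TBSO)-2-(3-ethoxy-3-oxopropyl)-3,4-dimethoxyphenyl]propanoic acid, via aldehyde 22 (not isolated)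
Conditions: TEMPO (0.2 equiv), PhI(OAc)2 (2.5 equiv), MeCN/H2O, rt
Reagents that add atoms: water, O
Why: Oxoammonium oxidation takes the primary alcohol through the aldehyde and its hydrate to the acid under nearly neutral conditions that spare the electron-rich arenes, the aryl silyl ether and the doubly benzylic C1–H.

Step 13
Reactants: 23 (3R)-3-Ar-3-[5-(TBSO)-2-(3-ethoxy-3-oxopropyl)-3,4-dimethoxyphenyl]propanoic acid
Product: 24 ethyl (3R)-3-Ar-3-[5-(TBSO)-2-(3-ethoxy-3-oxopropyl)-3,4-dimethoxyphenyl]propanoate
Conditions: EtOH (5 equiv), EDC·HCl (1.5 equiv), DMAP (0.1 equiv), CH2Cl2, 0 °C → rt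
Reagents that add atoms: ethanol, CCO
Why: Steglich esterification (carbodiimide activation with DMAP acyl transfer) under neutral conditions gives the second ethyl ester, so both arms are identical esters for enolisation and for the later equilibration in ethanol.

Step 14
Reactants: 24 ethyl (3R)-3-Ar-3-[5-(TBSO)-2-(3-ethoxy-3-oxopropyl)-3,4-dimethoxyphenyl]propanoate
Product: 26 diethyl (1R,2S,3S)-1-Ar-7-(TBSO)-5,6-dimethoxy-1,2,3,4-tetrahydronaphthalene-2,3-dicarboxylate (all-trans isomer expected to predominate; C2/C3 epimers are carried on), via dilithium bis-enolate 25 (not isolated)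
Conditions: LiN(iPr)2 (2.3 equiv), THF, −78 °C (24 added to the base); then CuCl2 (2.3 equiv) in DMF, −78 → 0 °C
Reagents that add atoms: none
Why: Oxidative coupling of a diester bis-enolate: both alpha positions (C2 and C3) are deprotonated, divalent copper removes one electron from each enolate, and the two alpha carbons join in a six-membered closure favoured by the ortho-disubstituted benzene tether. C2 and C3 form under kinetic control, with the C1 aryl group expected to bias the closure toward the all-trans isomer, and any epimers are corrected in step 15.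

Step 15
Reactants: 26 diethyl (1R,2S,3S)-1-Ar-7-(TBSO)-5,6-dimethoxy-1,2,3,4-tetrahydronaphthalene-2,3-dicarboxylate
Product: 27 diethyl (1R,2S,3S)-1-Ar-7-hydroxy-5,6-dimethoxy-1,2,3,4-tetrahydronaphthalene-2,3-dicarboxylate
Conditions: NaOEt (3 equiv), EtOH, argon, rt → 50 °C; then AcOH
Reagents that add atoms: none
Why: Ethoxide equilibrates C2 and C3 through their ester enolates to the all-trans, all-equatorial diester (C1 is not enolisable and stays fixed) and at the same time cleaves the phenolic silyl ether by attack at silicon; ethoxide with ethyl esters excludes transesterification.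

Step 16
Reactants: 27 diethyl (1R,2S,3S)-1-Ar-7-hydroxy-5,6-dimethoxy-1,2,3,4-tetrahydronaphthalene-2,3-dicarboxylate
Product: 28 (1R,2S,3S)-1-Ar-2,3-bis(hydroxymethyl)-5,6-dimethoxy-1,2,3,4-tetrahydronaphthalen-7-ol
Conditions: LiAlH4 (4 equiv), THF, 0 °C → rt; aqueous sodium potassium tartrate
Reagents that add atoms: none
Why: Hydride reduction of both esters to primary alcohols; the phenoxide formed in the flask only consumes hydride, and no stereocentre is touched because reduction occurs at the exocyclic carbonyl carbons.

Step 17
Reactants: 28 (1R,2S,3S)-1-Ar-2,3-bis(hydroxymethyl)-5,6-dimethoxy-1,2,3,4-tetrahydronaphthalen-7-ol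
Product: 29 (1R,2S,3S)-1-(4-hydroxy-3-methoxyphenyl)-2,3-bis(hydroxymethyl)-5,6-dimethoxy-1,2,3,4-tetrahydronaphthalen-7-ol
Conditions: H2 (1 atm), 10% Pd/C, EtOH/EtOAc, rt
Reagents that add atoms: none
Why: Hydrogenolysis of the benzyl aryl ether frees the ring C phenol; no other C–O bond is benzylic and the arenes are not reduced under these mild conditions.

## Compound list

1 | (triisopropylsilyl)acetylene | C#C[Si](C(C)C)(C(C)C)C(C)C | starting material
2 | ethyl (E)-3-iodoacrylate | CCOC(=O)/C=C/I | starting material
3 | ethyl (E)-5-(triisopropylsilyl)pent-2-en-4-ynoate | CCOC(=O)/C=C/C#C[Si](C(C)C)(C(C)C)C(C)C | intermediate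
4 | 4-(benzyloxy)-3-methoxyphenylboronic acid | COc1cc(B(O)O)ccc1OCc1ccccc1 | starting material
5 | ethyl (3R)-3-Ar-5-(triisopropylsilyl)pent-4-ynoate | CCOC(=O)C[C@@H](C#C[Si](C(C)C)(C(C)C)C(C)C)c1ccc(OCc2ccccc2)c(OC)c1 | intermediate
6 | (3R)-3-Ar-5-(triisopropylsilyl)pent-4-yn-1-ol | OCC[C@@H](C#C[Si](C(C)C)(C(C)C)C(C)C)c1ccc(OCc2ccccc2)c(OC)c1 | intermediate
7 | (3S)-3-Ar-pent-4-yn-1-ol | OCC[C@@H](C#C)c1ccc(OCc2ccccc2)c(OC)c1 | intermediate
8 | tert-butyl{[(3S)-3-Ar-pent-4-yn-1-yl]oxy}dimethylsilane | CC(C)(C)[Si](C)(C)OCC[C@@H](C#C)c1ccc(OCc2ccccc2)c(OC)c1 | intermediate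
9 | chlorobis(cyclopentadienyl)[(1E,3S)-3-Ar-5-(TBSO)pent-1-en-1-yl]zirconium (not isolated; cyclopentadienyl rings drawn σ-bonded) | CC(C)(C)[Si](C)(C)OCC[C@@H](/C=C/[Zr](Cl)(C1C=CC=C1)C1C=CC=C1)c1ccc(OCc2ccccc2)c(OC)c1 | intermediate
10 | tert-butyl{[(3S,4E)-3-Ar-5-iodopent-4-en-1-yl]oxy}dimethylsilane | CC(C)(C)[Si](C)(C)OCC[C@@H](/C=C/I)c1ccc(OCc2ccccc2)c(OC)c1 | intermediate
11 | dimethyl squarate (3,4-dimethoxycyclobut-3-ene-1,2-dione) | COC1=C(OC)C(=O)C1=O | starting material
12 | [(1E,3S)-3-Ar-5-(TBSO)pent-1-en-1-yl]lithium (not isolated) | CC(C)(C)[Si](C)(C)OCC[C@@H](/C=C/[Li])c1ccc(OCc2ccccc2)c(OC)c1 | intermediate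
13 | lithium 1-[(1E,3S)-3-Ar-5-(TBSO)pent-1-en-1-yl]-2,3-dimethoxy-4-oxocyclobut-2-en-1-olate (not isolated) | COC1=C(OC)C([O-])(/C=C/[C@H](CCO[Si](C)(C)C(C)(C)C)c2ccc(OCc3ccccc3)c(OC)c2)C1=O.[Li+] | intermediate
14 | 4-[(1E,3S)-3-Ar-5-(TBSO)pent-1-en-1-yl]-4-(TBSO)-2,3-dimethoxycyclobut-2-en-1-one (both epimers at the ring carbon) | COC1=C(OC)C(O[Si](C)(C)C(C)(C)C)(/C=C/[C@H](CCO[Si](C)(C)C(C)(C)C)c2ccc(OCc3ccccc3)c(OC)c2)C1=O | intermediate
15 | (3Z,5E,7S)-7-Ar-4,9-bis(TBSO)-2,3-dimethoxynona-1,3,5-trien-1-one, the dienylketene (not isolated) | COC(=C=O)/C(OC)=C(/O[Si](C)(C)C(C)(C)C)\C=C\[C@H](CCO[Si](C)(C)C(C)(C)C)c1ccc(OCc2ccccc2)c(OC)c1 | intermediate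
16 | 6-[(1S)-1-Ar-3-(TBSO)propyl]-4-(TBSO)-2,3-dimethoxycyclohexa-2,4-dien-1-one, either configuration at C6 (not isolated) | COC1=C(OC)C(O[Si](C)(C)C(C)(C)C)=CC([C@H](CCO[Si](C)(C)C(C)(C)C)c2ccc(OCc3ccccc3)c(OC)c2)C1=O | intermediate
17 | 2-[(1R)-1-Ar-3-(TBSO)propyl]-4-(TBSO)-5,6-dimethoxyphenol | COc1cc([C@@H](CCO[Si](C)(C)C(C)(C)C)c2cc(O[Si](C)(C)C(C)(C)C)c(OC)c(OC)c2O)ccc1OCc1ccccc1 | intermediate
18 | 2-[(1R)-1-Ar-3-(TBSO)propyl]-4-(TBSO)-5,6-dimethoxyphenyl trifluoromethanesulfonate | COc1cc([C@@H](CCO[Si](C)(C)C(C)(C)C)c2cc(O[Si](C)(C)C(C)(C)C)c(OC)c(OC)c2OS(=O)(=O)C(F)(F)F)ccc1OCc1ccccc1 | intermediate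
19 | (3-ethoxy-3-oxopropyl)zinc bromide | CCOC(=O)CC[Zn]Br | starting material
20 | ethyl 3-{2-[(1R)-1-Ar-3-(TBSO)propyl]-4-(TBSO)-5,6-dimethoxyphenyl}propanoate | COc1cc([C@@H](CCO[Si](C)(C)C(C)(C)C)c2cc(O[Si](C)(C)C(C)(C)C)c(OC)c(OC)c2CCC(=O)OCC)ccc1OCc1ccccc1 | intermediate
21 | ethyl 3-{2-[(1R)-1-Ar-3-hydroxypropyl]-4-(TBSO)-5,6-dimethoxyphenyl}propanoate | COc1cc([C@@H](CCO)c2cc(O[Si](C)(C)C(C)(C)C)c(OC)c(OC)c2CCC(=O)OCC)ccc1OCc1ccccc1 | intermediate
22 | ethyl 3-{2-[(1R)-1-Ar-3-oxopropyl]-4-(TBSO)-5,6-dimethoxyphenyl}propanoate (not isolated) | COc1cc([C@@H](CC=O)c2cc(O[Si](C)(C)C(C)(C)C)c(OC)c(OC)c2CCC(=O)OCC)ccc1OCc1ccccc1 | intermediate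
23 | (3R)-3-Ar-3-[5-(TBSO)-2-(3-ethoxy-3-oxopropyl)-3,4-dimethoxyphenyl]propanoic acid | COc1cc([C@@H](CC(=O)O)c2cc(O[Si](C)(C)C(C)(C)C)c(OC)c(OC)c2CCC(=O)OCC)ccc1OCc1ccccc1 | intermediate
24 | ethyl (3R)-3-Ar-3-[5-(TBSO)-2-(3-ethoxy-3-oxopropyl)-3,4-dimethoxyphenyl]propanoate | COc1cc([C@@H](CC(=O)OCC)c2cc(O[Si](C)(C)C(C)(C)C)c(OC)c(OC)c2CCC(=O)OCC)ccc1OCc1ccccc1 | intermediate
25 | dilithium bis-enolate of 24, enolised at C2 and C3 (not isolated) | COc1cc([C@@H](C=C([O-])OCC)c2cc(O[Si](C)(C)C(C)(C)C)c(OC)c(OC)c2CC=C([O-])OCC)ccc1OCc1ccccc1.[Li+].[Li+] | intermediate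
26 | diethyl (1R,2S,3S)-1-Ar-7-(TBSO)-5,6-dimethoxy-1,2,3,4-tetrahydronaphthalene-2,3-dicarboxylate | COc1cc([C@@H]2c3cc(O[Si](C)(C)C(C)(C)C)c(OC)c(OC)c3C[C@H](C(=O)OCC)[C@H]2C(=O)OCC)ccc1OCc1ccccc1 | intermediate
27 | diethyl (1R,2S,3S)-1-Ar-7-hydroxy-5,6-dimethoxy-1,2,3,4-tetrahydronaphthalene-2,3-dicarboxylate | COc1cc([C@@H]2c3cc(O)c(OC)c(OC)c3C[C@H](C(=O)OCC)[C@H]2C(=O)OCC)ccc1OCc1ccccc1 | intermediate
28 | (1R,2S,3S)-1-Ar-2,3-bis(hydroxymethyl)-5,6-dimethoxy-1,2,3,4-tetrahydronaphthalen-7-ol | COc1cc([C@@H]2c3cc(O)c(OC)c(OC)c3C[C@H](CO)[C@H]2CO)ccc1OCc1ccccc1 | intermediate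
29 | (1R,2S,3S)-1-(4-hydroxy-3-methoxyphenyl)-2,3-bis(hydroxymethyl)-5,6-dimethoxy-1,2,3,4-tetrahydronaphthalen-7-ol | COc1cc([C@@H]2c3cc(O)c(OC)c(OC)c3C[C@H](CO)[C@H]2CO)ccc1O | target

## Step count and least certain steps

Total step count: 17. Longest linear sequence: 17 steps (from 1 and 2 to 29); the other coupling partners 4, 11 and 19 are bought.

Step 8 (key step). The most likely failure is partial inward rotation of the bulky silyloxy group during ring opening, which would give a ketene that cannot cyclise and is lost to dimerisation or to traces of water; thermal loss of the silyl group before ring opening is a second possibility. The fallback sets out from 10 and 11 and returns at 17. The alkoxide 13 is quenched with aqueous NH4Cl, not with the silyl triflate, to give 4-[(1E,3S)-3-Ar-5-(TBSO)pent-1-en-1-yl]-4-hydroxy-2,3-dimethoxycyclobut-2-en-1-one F1. Heating F1 in toluene under argon, the original hydroxy form of this ring expansion, should give 2-[(1R)-1-Ar-3-(TBSO)propyl]-5,6-dimethoxybenzene-1,4-diol F2, kept reduced by a Na2S2O4 wash. F2 is then silylated with TBSCl and imidazole at the C7 hydroxyl, which lies between a methoxy group and a hydrogen, whereas the C4a hydroxyl lies between a methoxy group and the branched benzylic substituent; this gives 17. The approach changes from differentiating the two oxygens before the ring expansion to differentiating them afterwards by steric access.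

Step 14. The most likely failures are incomplete double enolisation followed by intermolecular coupling or Claisen-type condensation between the two ester arms, and alpha-chlorination of an enolate by the copper halide in place of C–C bond formation. The fallback sets out from 24 and returns at 26. 24 is converted with LiN(iPr)2 and Me3SiCl into the bis(trimethylsilyl ketene acetal) of 24 F3, which is freed from amine and salts and treated with TiCl4 in CH2Cl2 at −78 °C. Silicon–titanium exchange gives two enolates of tetravalent titanium that couple within the molecule as titanium is reduced; oxidative coupling of ketene silyl acetals is known chemistry, and it replaces the strongly basic dianion by a neutral, purifiable intermediate.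

Step 10. The most likely failures are slow oxidative addition at the electron-rich triflate flanked by two ortho substituents, and β-hydride elimination or protonation of the alkylpalladium, which would return the reduced arene. The fallback sets out from 18 and returns at 20. Suzuki–Miyaura coupling of 18 with bought ethyl (E)-3-(4,4,5,5-tetramethyl-1,3,2-dioxaborolan-2-yl)acrylate (Pd(OAc)2, SPhos, anhydrous K3PO4, toluene, 80 °C), a coupling that tolerates hindered triflates and involves no alkylmetal, should give ethyl (2E)-3-{2-[(1R)-1-Ar-3-(TBSO)propyl]-4-(TBSO)-5,6-dimethoxyphenyl}prop-2-enoate F4. Conjugate reduction of F4 with NaBH4 and NiCl2·6H2O in EtOH/THF at 0 °C, which leaves the benzyl ether in place, gives 20.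

Step 2. The most likely failures are competing 1,6-addition across the enyne (allene formation), protodeboronation of the electron-rich boronic acid before transmetalation, and insufficient facial selectivity with an ester acceptor. The fallback sets out from 1 and returns at 5, and reverses the roles of the partners. Bought 4-(benzyloxy)-3-methoxybenzaldehyde is condensed with Meldrum's acid (Knoevenagel) to give 5-[4-(benzyloxy)-3-methoxybenzylidene]-2,2-dimethyl-1,3-dioxane-4,6-dione F5. Asymmetric conjugate alkynylation of F5 with 1, catalysed by [Rh(OAc)(C2H4)2]2 and a chiral bisphosphine, sets the same stereocentre in 5-[(1R)-1-Ar-3-(triisopropylsilyl)prop-2-yn-1-yl]-2,2-dimethyl-1,3-dioxane-4,6-dione F6. Heating F6 in EtOH/pyridine opens the dioxanedione and decarboxylates it to 5.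

## Further compounds

F1 | step 8 | 4-[(1E,3S)-3-Ar-5-(TBSO)pent-1-en-1-yl]-4-hydroxy-2,3-dimethoxycyclobut-2-en-1-one | COC1=C(OC)C(O)(/C=C/[C@H](CCO[Si](C)(C)C(C)(C)C)c2ccc(OCc3ccccc3)c(OC)c2)C1=O
F2 | step 8 | 2-[(1R)-1-Ar-3-(TBSO)propyl]-5,6-dimethoxybenzene-1,4-diol | COc1cc([C@@H](CCO[Si](C)(C)C(C)(C)C)c2cc(O)c(OC)c(OC)c2O)ccc1OCc1ccccc1
F3 | step 14 | bis(trimethylsilyl ketene acetal) of 24 | COc1cc([C@@H](C=C(OCC)O[Si](C)(C)C)c2cc(O[Si](C)(C)C(C)(C)C)c(OC)c(OC)c2CC=C(OCC)O[Si](C)(C)C)ccc1OCc1ccccc1
F4 | step 10 | ethyl (2E)-3-{2-[(1R)-1-Ar-3-(TBSO)propyl]-4-(TBSO)-5,6-dimethoxyphenyl}prop-2-enoate | COc1cc([C@@H](CCO[Si](C)(C)C(C)(C)C)c2cc(O[Si](C)(C)C(C)(C)C)c(OC)c(OC)c2/C=C/C(=O)OCC)ccc1OCc1ccccc1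
F5 | step 2 | 5-[4-(benzyloxy)-3-methoxybenzylidene]-2,2-dimethyl-1,3-dioxane-4,6-dione | COc1cc(C=C2C(=O)OC(C)(C)OC2=O)ccc1OCc1ccccc1
F6 | step 2 | 5-[(1R)-1-Ar-3-(triisopropylsilyl)prop-2-yn-1-yl]-2,2-dimethyl-1,3-dioxane-4,6-dione | COc1cc([C@H](C#C[Si](C(C)C)(C(C)C)C(C)C)C2C(=O)OC(C)(C)OC2=O)ccc1OCc1ccccc1
A1 | alternative 1 | trans-1-[(E)-3-(4-benzyloxy-2,3-dimethoxyphenyl)acryloyl]-3-[(E)-3-(4-hydroxy-3-methoxyphenyl)acryloyl]-4,5-diphenylimidazolidin-2-one (one enantiomer; the structures of A1 and A2 do not show the hand of the auxiliary) | COc1cc(/C=C/C(=O)N2C(=O)N(C(=O)/C=C/c3ccc(OCc4ccccc4)c(OC)c3OC)C(c3ccccc3)C2c2ccccc2)ccc1O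
A2 | alternative 1 | 7-benzyloxy-1-(4-hydroxy-3-methoxyphenyl)-5,6-dimethoxy-1,2-dihydronaphthalene-2,3-dicarbonyl unit bridged by the diphenylimidazolidinone, C1 and C2 as in the target | COc1cc([C@@H]2c3cc(OCc4ccccc4)c(OC)c(OC)c3C=C3C(=O)N4C(c5ccccc5)C(c5ccccc5)N(C4=O)C(=O)[C@H]32)ccc1O
A3 | alternative 2 | methyl 4-Ar-5,6-bis(benzyloxymethyl)-7-(3,4-dimethoxyfuran-2-yl)hept-2-ynoate, the three stereocentres as in the target | COC(=O)C#C[C@@H](c1ccc(OCc2ccccc2)c(OC)c1)[C@H](COCc1ccccc1)[C@@H](COCc1ccccc1)Cc1occ(OC)c1OC
A4 | alternative 2 | methyl all-trans-1-Ar-2,3-bis(benzyloxymethyl)-7-hydroxy-5,6-dimethoxy-1,2,3,4-tetrahydronaphthalene-8-carboxylate | COc1cc([C@@H]2c3c(C(=O)OC)c(O)c(OC)c(OC)c3C[C@H](COCc3ccccc3)[C@H]2COCc2ccccc2)ccc1OCc1ccccc1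
A5 | alternative 3 | 3-(benzyloxymethyl)-4-{4-benzyloxy-2,3-dimethoxy-6-[hydroxy(4-hydroxy-3-methoxyphenyl)methyl]phenyl}butanal, C3 as in the target, either carbinol epimer | O=CC[C@@H](COCc1ccccc1)Cc1c(OC)c(OC)c(OCc2ccccc2)cc1C(O)c1ccc(O)c(OC)c1
A6 | alternative 3 | all-trans-7-benzyloxy-3-(benzyloxymethyl)-1-(4-hydroxy-3-methoxyphenyl)-5,6-dimethoxy-1,2,3,4-tetrahydronaphthalene-2-carbaldehyde | COc1cc([C@@H]2c3cc(OCc4ccccc4)c(OC)c(OC)c3C[C@H](COCc3ccccc3)[C@H]2C=O)ccc1O
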